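## Plan

- **Enabling feature:** in the 1,2-dioxane ring (O1–O2–C3–C4–C5–C6) the tertiary peroxy carbons C3 and C6 are homochiral, with the two methyl groups trans. The ring, both methyls and the first carbon of each arm are therefore C2-symmetric about the axis through the midpoints of O1–O2 and C4–C5.
- **Retrosynthesis:** first cut the C1'–C2' bond of each arm (two olefinations), which leads back to the C2-symmetric (3R,6R)-dialdehyde. Then cut C3–O2 and C6–O1 together, which leads back to H2O2 and a C2-symmetric bis-epoxide.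
- **Forward order:** hexa-1,5-diyne gives the (E,E)-diene diol, then two temporary oxiranes. A one-flask double opening by H2O2 closes the dioxane, the only ring that is built. Glycol cleavage removes the two helper CH2OH carbons. The acid arm follows (stabilised Wittig), then the arylalkyl arm (Wittig), then diimide and saponification.
- **Stereochemistry:** L-(+)-diethyl tartrate sets all four oxirane centres, and C3 and C6 arise from them by double inversion. The two formyl groups of the dialdehyde are homotopic, so mono-olefination gives one stereoisomer whichever group reacts.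

Key step: step 4

Assumption: compounds 1, 11 and 13 are taken as catalogue items. Anhydrous ethereal H2O2 is obtained by extracting the aqueous reagent into Et2O and drying. TBDPS = tert-butyldiphenylsilyl.

## Route

Step 1
Reactants: 1 hexa-1,5-diyne
Product: 4 (2E,6E)-3,6-dimethylocta-2,6-diene-1,8-diol, via bis(alkenylalane) 2 (not isolated), via dilithium bis(alanate) 3 (not isolated)
Conditions: Me3Al (5 equiv), Cp2ZrCl2 (0.4 equiv), CH2Cl2, 0 °C to rt; volatiles off; n-BuLi (2.1 equiv), hexane/THF, −78 to 0 °C; (CH2O)n, rt; aq HCl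
Reagents that add atoms: trimethylaluminium C[Al](C)C; paraformaldehyde (as formaldehyde) C=O; n-butyllithium [Li]CCCC (atoms in 3 only)
Why: Negishi zirconium-catalysed methylalumination adds Me and Al syn across each terminal alkyne with Me on the internal carbon, and the alanate is hydroxymethylated with retention, which fixes both E-trisubstituted allylic alcohols.

Step 2
Reactants: 4 (2E,6E)-3,6-dimethylocta-2,6-diene-1,8-diol
Product: 5 (2S,3S,6S,7S)-2,3:6,7-diepoxy-3,6-dimethyloctane-1,8-diol
Conditions: Ti(OiPr)4 (0.2 equiv), L-(+)-diethyl tartrate (0.25 equiv), t-BuOOH (4 equiv, decane), 4 Å MS, CH2Cl2, −20 °C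
Reagents that add atoms: tert-butyl hydroperoxide CC(C)(C)OO
Why: Twofold Sharpless asymmetric epoxidation under reagent control should give the (S,S)-oxirane at each geraniol-type E-allylic alcohol, and minor-face events end up in a separable meso-type diastereomer, so the enantiomeric purity of the C2 isomer should rise (Horeau amplification).

Step 3
Reactants: 5 (2S,3S,6S,7S)-2,3:6,7-diepoxy-3,6-dimethyloctane-1,8-diol
Product: 6 (2S,3S,6S,7S)-1,8-bis(TBDPS-oxy)-2,3:6,7-diepoxy-3,6-dimethyloctane
Conditions: TBDPSCl (2.3 equiv), imidazole, DMF, 0 °C to rt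
Reagents that add atoms: tert-butyl(chloro)diphenylsilane CC(C)(C)[Si](Cl)(c1ccccc1)c2ccccc2
Why: Standard silylation of primary alcohols gives an acid-stable, non-participating ether that makes the substrate ether-soluble, lets excess H2O2 be washed out later and shields the neighbouring carbinol oxygen in step 4.

Step 4
Reactants: 6 (2S,3S,6S,7S)-1,8-bis(TBDPS-oxy)-2,3:6,7-diepoxy-3,6-dimethyloctane
Product: 8 (1S,1'S)-1,1'-[(3R,6R)-3,6-dimethyl-1,2-dioxane-3,6-diyl]bis[2-(TBDPS-oxy)ethan-1-ol], via hydroperoxy epoxide 7 (not isolated)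
Conditions: H2O2 (anhydrous, ca. 0.5 M in Et2O, 5 equiv), H3PMo12O40 (5 mol %), Et2O, 0 °C to rt; water wash
Reagents that add atoms: hydrogen peroxide OO
Why: Proposed new method: the heteropoly acid activates one of the two homotopic oxiranes of 6, H2O2 attacks its tertiary carbon from the rear (borderline SN2) to give hydroperoxide 7, and the terminal oxygen of that OOH group then opens the second activated oxirane at its tertiary carbon, so that one molecule of H2O2 supplies O1–O2 and both C–O bonds. The closest known reaction types are the molybdenum-acid-catalysed perhydrolysis of trisubstituted epoxides to β-hydroxy hydroperoxides and the acid-catalysed cyclisation of hydroperoxy epoxides to 1,2-dioxanes; new is only their coupling on a bis-epoxide in one flask. The 1,2-dioxane closes in the 6-exo-tet mode through a chair that places both large arms equatorial and both methyl groups axial. C3 and C6 are each fixed by inversion of an (S)-oxirane carbon that the tartrate has set, which gives (3R,6R) without any call on substrate diastereoselection, while the two carbinol carbons keep their C–O bonds and stay (S). The step needs attack at the tertiary and not the secondary oxirane carbon, secured by the cation-stabilising alkyl groups and by the inductive deactivation of the carbon next to CH2OSi. It also needs the tethered OOH to beat a second H2O2, the new secondary OH and the neighbouring oxirane oxygen, secured by the alpha effect, by the two quaternary carbons that fold the C3–C6 chain (high effective molarity), by the TBDPS group flanking that OH and by the Lewis-basic ether medium that tempers the acid.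

Step 5
Reactants: 8 (1S,1'S)-1,1'-[(3R,6R)-3,6-dimethyl-1,2-dioxane-3,6-diyl]bis[2-(TBDPS-oxy)ethan-1-ol]
Product: 9 (1S,1'S)-1,1'-[(3R,6R)-3,6-dimethyl-1,2-dioxane-3,6-diyl]bis(ethane-1,2-diol)
Conditions: TBAF (2.5 equiv), AcOH (2.5 equiv), THF, 0 °C to rt
Reagents that add atoms: none
Why: Fluoride desilylation buffered with AcOH keeps the alkoxide concentration low (no Grob-type fragmentation of the β-hydroxy peroxide), and the bis-tertiary peroxide has no α-hydrogen for a Kornblum–DeLaMare cleavage.

Step 6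
Reactants: 9 (1S,1'S)-1,1'-[(3R,6R)-3,6-dimethyl-1,2-dioxane-3,6-diyl]bis(ethane-1,2-diol)
Product: 10 (3R,6R)-3,6-dimethyl-1,2-dioxane-3,6-dicarbaldehyde
Conditions: NaIO4 (2.5 equiv), THF/H2O, 0 °C to rt
Reagents that add atoms: none
Why: Malaprade glycol cleavage excises both helper CH2OH carbons under near-neutral conditions that leave dialkyl peroxides intact, and the α-quaternary aldehydes formed cannot epimerise.

Step 7
Reactants: 10 (3R,6R)-3,6-dimethyl-1,2-dioxane-3,6-dicarbaldehyde; 11 methyl (triphenyl-λ5-phosphanylidene)acetate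
Product: 12 methyl (E)-3-[(3R,6R)-6-formyl-3,6-dimethyl-1,2-dioxan-3-yl]prop-2-enoate
Conditions: 11 (0.9 equiv, slow addition), CH2Cl2, 0 °C to rt; unreacted 10 recycled
Reagents that add atoms: none
Why: The Wittig reaction of a stabilised ylide is E-selective, neutral and known on α-peroxy aldehydes, and because the two formyl groups are homotopic a deficit of ylide should give the mono-adduct as one stereoisomer.

Step 8
Reactants: 13 (7-bromoheptyl)benzene
Product: 14 (7-phenylheptyl)triphenylphosphonium bromide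
Conditions: PPh3, MeCN, reflux
Reagents that add atoms: triphenylphosphine c1ccc(cc1)P(c2ccccc2)c3ccccc3
Why: SN2 quaternisation of triphenylphosphine by a primary bromide is the standard entry to a Wittig salt.

Step 9
Reactants: 12 methyl (E)-3-[(3R,6R)-6-formyl-3,6-dimethyl-1,2-dioxan-3-yl]prop-2-enoate; 14 (7-phenylheptyl)triphenylphosphonium bromide
Product: 16 methyl (E)-3-{(3R,6R)-3,6-dimethyl-6-[(Z)-8-phenyloct-1-en-1-yl]-1,2-dioxan-3-yl}prop-2-enoate, via phosphonium ylide 15 (not isolated)
Conditions: 14, NaHMDS, THF, −78 °C; then 12, −78 to 0 °C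
Reagents that add atoms: none
Why: The Wittig reaction of a non-stabilised ylide adds faster to the aldehyde than to the enoate at low temperature, 12 has no enolisable position, Wittig olefination of quaternary α-peroxy aldehydes is known, and the alkene geometry is irrelevant because it is reduced next.

Step 10
Reactants: 16 methyl (E)-3-{(3R,6R)-3,6-dimethyl-6-[(Z)-8-phenyloct-1-en-1-yl]-1,2-dioxan-3-yl}prop-2-enoate
Product: 17 methyl 3-[(3R,6S)-3,6-dimethyl-6-(8-phenyloctyl)-1,2-dioxan-3-yl]propanoate
Conditions: KO2CN=NCO2K (excess, in portions), AcOH, MeOH, 0 °C to rt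
Reagents that add atoms: none
Why: Diimide reduction transfers H2 concertedly to both C=C bonds and leaves the O–O bond and the arene untouched, where catalytic hydrogenation would cleave the peroxide (the change of one descriptor from R to S reflects only a change of priority).

Step 11
Reactants: 17 methyl 3-[(3R,6S)-3,6-dimethyl-6-(8-phenyloctyl)-1,2-dioxan-3-yl]propanoate
Product: 18 3-[(3R,6S)-3,6-dimethyl-6-(8-phenyloctyl)-1,2-dioxan-3-yl]propanoic acid
Conditions: LiOH, THF/MeOH/H2O, 0 °C to rt; then 1 M HCl to pH 3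
Reagents that add atoms: lithium hydroxide [Li+].[OH-]
Why: Saponification of a methyl ester is safe here because the peroxide carbons are fully substituted, so base can neither abstract an α-hydrogen nor epimerise a centre.

## Compound list

1 | hexa-1,5-diyne | C#CCCC#C | starting material
2 | (1E,5E)-1,6-bis(dimethylalumanyl)-2,5-dimethylhexa-1,5-diene | C[Al](C)/C=C(\C)CC/C(C)=C/[Al](C)C | intermediate
3 | dilithium bis(butyldimethylalanate) derived from 2 | [Li+].[Li+].CCCC[Al-](C)(C)/C=C(\C)CC/C(C)=C/[Al-](C)(C)CCCC | intermediate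
4 | (2E,6E)-3,6-dimethylocta-2,6-diene-1,8-diol | OC/C=C(\C)CC/C(C)=C/CO | intermediate
5 | (2S,3S,6S,7S)-2,3:6,7-diepoxy-3,6-dimethyloctane-1,8-diol | OC[C@@H]1O[C@@]1(C)CC[C@]2(C)O[C@H]2CO | intermediate
6 | (2S,3S,6S,7S)-1,8-bis(TBDPS-oxy)-2,3:6,7-diepoxy-3,6-dimethyloctane | CC(C)(C)[Si](c1ccccc1)(c2ccccc2)OC[C@@H]3O[C@@]3(C)CC[C@]4(C)O[C@H]4CO[Si](c5ccccc5)(c6ccccc6)C(C)(C)C | intermediate
7 | (2S,3R)-1-(TBDPS-oxy)-3-hydroperoxy-3-methyl-5-{(2S,3S)-2-methyl-3-[(TBDPS-oxy)methyl]oxiran-2-yl}pentan-2-ol | CC(C)(C)[Si](c1ccccc1)(c2ccccc2)OC[C@H](O)[C@](C)(OO)CC[C@]3(C)O[C@H]3CO[Si](c4ccccc4)(c5ccccc5)C(C)(C)C | intermediate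
8 | (1S,1'S)-1,1'-[(3R,6R)-3,6-dimethyl-1,2-dioxane-3,6-diyl]bis[2-(TBDPS-oxy)ethan-1-ol] | CC(C)(C)[Si](c1ccccc1)(c2ccccc2)OC[C@H](O)[C@@]3(C)CC[C@](C)([C@@H](O)CO[Si](c4ccccc4)(c5ccccc5)C(C)(C)C)OO3 | intermediate
9 | (1S,1'S)-1,1'-[(3R,6R)-3,6-dimethyl-1,2-dioxane-3,6-diyl]bis(ethane-1,2-diol) | OC[C@H](O)[C@@]1(C)CC[C@](C)([C@@H](O)CO)OO1 | intermediate
10 | (3R,6R)-3,6-dimethyl-1,2-dioxane-3,6-dicarbaldehyde | O=C[C@@]1(C)CC[C@](C)(C=O)OO1 | intermediate
11 | methyl (triphenyl-λ5-phosphanylidene)acetate | COC(=O)C=P(c1ccccc1)(c2ccccc2)c3ccccc3 | starting material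
12 | methyl (E)-3-[(3R,6R)-6-formyl-3,6-dimethyl-1,2-dioxan-3-yl]prop-2-enoate | C[C@]1(C=O)CC[C@](C)(/C=C/C(=O)OC)OO1 | intermediate
13 | (7-bromoheptyl)benzene | BrCCCCCCCc1ccccc1 | starting material
14 | (7-phenylheptyl)triphenylphosphonium bromide | [Br-].c1ccc(cc1)CCCCCCC[P+](c2ccccc2)(c3ccccc3)c4ccccc4 | intermediate
15 | (7-phenylheptylidene)triphenyl-λ5-phosphane | c1ccc(cc1)CCCCCCC=P(c2ccccc2)(c3ccccc3)c4ccccc4 | intermediate
16 | methyl (E)-3-{(3R,6R)-3,6-dimethyl-6-[(Z)-8-phenyloct-1-en-1-yl]-1,2-dioxan-3-yl}prop-2-enoate | C[C@]1(/C=C\CCCCCCc2ccccc2)CC[C@](C)(/C=C/C(=O)OC)OO1 | intermediate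
17 | methyl 3-[(3R,6S)-3,6-dimethyl-6-(8-phenyloctyl)-1,2-dioxan-3-yl]propanoate | C[C@]1(CCCCCCCCc2ccccc2)CC[C@](C)(CCC(=O)OC)OO1 | intermediate
18 | 3-[(3R,6S)-3,6-dimethyl-6-(8-phenyloctyl)-1,2-dioxan-3-yl]propanoic acid | C[C@]1(CCCCCCCCc2ccccc2)CC[C@](C)(CCC(=O)O)OO1 | target

## Count and risks

Total step count: 11. Longest linear sequence: 10 (steps 1–7 and 9–11).

**Step 4 (proposed new method).**
- **What may go wrong:** the second oxirane may be opened by another molecule of H2O2, by the newly freed secondary hydroxyl or by the neighbouring oxirane oxygen before the tethered OOH closes the ring. Partial ionisation at the tertiary carbon may also erode the inversion.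
- **Fallback (known chemistry, from 4, back at 8):** the two C–O bonds are made in separate operations, so that no second oxirane is present while H2O2 is.
  - Diol 4 is monosilylated (TBDPSCl, 1 equiv) to the mono-TBDPS ether F1.
  - Sharpless epoxidation with L-(+)-diethyl tartrate gives the (2S,3S)-epoxy alcohol F2, and silylation gives the alkenyl epoxide F3.
  - H3PMo12O40-catalysed perhydrolysis gives the alkenyl β-hydroxy hydroperoxide F4.
  - mCPBA then epoxidises the remaining alkene on both faces, to 7 and to its (6R,7R)-oxirane diastereomer F5.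
  - Camphorsulfonic acid closes both by 6-exo opening, 7 to 8 and F5 to the meso cis-dimethyl dioxane F6, which is removed by chromatography. Enantiomeric purity then rests on F2.

**Step 7.**
- **What may go wrong:** the second formyl group may also be olefinated. Material may be lost through hydration, volatility or fragmentation while two α-peroxy aldehydes are exposed at once.
- **Fallback (from 8, back at 12):** the symmetry is broken at the silyl ether stage, so that only one aldehyde exists at a time.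
  - One equivalent of TBAF/AcOH gives the mono-silyl triol F7.
  - NaIO4 cleaves its only free glycol to the mono-aldehyde F8.
  - Wittig reaction with 11 gives the silyl-protected enoate F9.
  - TBAF/AcOH gives the enoate diol F10, and NaIO4 gives 12.

**Step 9.**
- **What may go wrong:** addition to the neopentyl-type aldehyde may be slow, which would leave the basic ylide time to attack the O–O bond or the enoate.
- **Fallback (from 13 and 12, back at 17):** a Julia–Kocienski olefination under Barbier conditions, in which the carbanion never accumulates and no phosphorus reagent is present.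
  - Bromide 13 and 1-phenyl-1H-tetrazole-5-thiol (K2CO3, acetone) give the tetrazolyl sulfide F11.
  - H2O2 with (NH4)6Mo7O24 gives the tetrazolyl sulfone F12.
  - KHMDS added to a mixture of F12 and 12 (THF, −78 °C) gives the (E,E)-diene ester F13.
  - The diimide conditions of step 10 reduce F13 to 17.

## Further compounds

F1 | step 4 | (2E,6E)-8-(TBDPS-oxy)-3,6-dimethylocta-2,6-dien-1-ol | OC/C=C(\C)CC/C(C)=C/CO[Si](c1ccccc1)(c2ccccc2)C(C)(C)C
F2 | step 4 | {(2S,3S)-3-[(E)-5-(TBDPS-oxy)-3-methylpent-3-en-1-yl]-3-methyloxiran-2-yl}methanol | OC[C@@H]1O[C@@]1(C)CC/C(C)=C/CO[Si](c2ccccc2)(c3ccccc3)C(C)(C)C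
F3 | step 4 | TBDPS ether of F2 | CC(C)(C)[Si](c1ccccc1)(c2ccccc2)OC[C@@H]3O[C@@]3(C)CC/C(C)=C/CO[Si](c4ccccc4)(c5ccccc5)C(C)(C)C
F4 | step 4 | (2S,3R,6E)-1,8-bis(TBDPS-oxy)-3-hydroperoxy-3,6-dimethyloct-6-en-2-ol | CC(C)(C)[Si](c1ccccc1)(c2ccccc2)OC[C@H](O)[C@](C)(OO)CC/C(C)=C/CO[Si](c3ccccc3)(c4ccccc4)C(C)(C)C
F5 | step 4 | (6R,7R)-oxirane diastereomer of 7 | CC(C)(C)[Si](c1ccccc1)(c2ccccc2)OC[C@H](O)[C@](C)(OO)CC[C@@]3(C)O[C@@H]3CO[Si](c4ccccc4)(c5ccccc5)C(C)(C)C
F6 | step 4 | meso cis-3,6-dimethyl diastereomer of 8 | CC(C)(C)[Si](c1ccccc1)(c2ccccc2)OC[C@H](O)[C@@]3(C)CC[C@@](C)([C@H](O)CO[Si](c4ccccc4)(c5ccccc5)C(C)(C)C)OO3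
F7 | step 7 | (S)-1-{(3R,6R)-6-[(S)-2-(TBDPS-oxy)-1-hydroxyethyl]-3,6-dimethyl-1,2-dioxan-3-yl}ethane-1,2-diol | OC[C@H](O)[C@@]1(C)CC[C@](C)([C@@H](O)CO[Si](c2ccccc2)(c3ccccc3)C(C)(C)C)OO1
F8 | step 7 | (3R,6R)-6-[(S)-2-(TBDPS-oxy)-1-hydroxyethyl]-3,6-dimethyl-1,2-dioxane-3-carbaldehyde | O=C[C@@]1(C)CC[C@](C)([C@@H](O)CO[Si](c2ccccc2)(c3ccccc3)C(C)(C)C)OO1
F9 | step 7 | methyl (E)-3-{(3R,6R)-6-[(S)-2-(TBDPS-oxy)-1-hydroxyethyl]-3,6-dimethyl-1,2-dioxan-3-yl}prop-2-enoate | COC(=O)/C=C/[C@@]1(C)CC[C@](C)([C@@H](O)CO[Si](c2ccccc2)(c3ccccc3)C(C)(C)C)OO1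
F10 | step 7 | methyl (E)-3-{(3R,6R)-6-[(S)-1,2-dihydroxyethyl]-3,6-dimethyl-1,2-dioxan-3-yl}prop-2-enoate | COC(=O)/C=C/[C@@]1(C)CC[C@](C)([C@@H](O)CO)OO1
F11 | step 9 | 1-phenyl-5-[(7-phenylheptyl)sulfanyl]-1H-tetrazole | C(CCCCCCc1ccccc1)Sc2nnnn2-c3ccccc3
F12 | step 9 | 1-phenyl-5-[(7-phenylheptyl)sulfonyl]-1H-tetrazole | O=S(=O)(CCCCCCCc1ccccc1)c2nnnn2-c3ccccc3
F13 | step 9 | methyl (E)-3-{(3R,6R)-3,6-dimethyl-6-[(E)-8-phenyloct-1-en-1-yl]-1,2-dioxan-3-yl}prop-2-enoate | C[C@]1(/C=C/CCCCCCc2ccccc2)CC[C@](C)(/C=C/C(=O)OC)OO1
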